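## Structural features

The target is a symmetrical dimer: two 5,7-dihydroxy-2,2-dimethylchroman units are joined through their C6 atoms to one sp3 methine, which also carries a 5-methylhexyl chain, and each C8 bears an isobutyryl group. Each benzene ring is fully substituted and is a phloroglucinol core in which one of the three oxygens (O1) is tied into the dihydropyran ring O1–C2(Me)2–C3–C4–C4a–C8a. There is no stereocentre: the bridging carbon carries two identical aryl groups, so no stereocentres stand next to each other and no configuration has to be set. The fragile element is the bis-benzylic methine between two very electron-rich rings, which is open to acid-induced ipso-protonation with retro-Friedel–Crafts cleavage and to oxidation towards a quinone methide; the free polyphenols are also air-sensitive in base. The real difficulty is regiochemical: O1 must sit ortho to the acyl-bearing C8 and para to the bridge-bearing C6, whereas prenylation and cyclisation of a preformed phloroglucinol can close the pyran onto either flanking hydroxyl. The key step uses the fact that each arene holds the contiguous carbon sequence C5–C4a–C8a–C8–C7–C6, with O1 on C8a. If C4a=C8a is already the enol ether double bond of a dihydropyran whose C4a carries the ester carbon (future C5) and whose C8a carries a CH2 (future C8), the ring holds these two groups cis. One C5–C6 bond then completes each benzene ring, and O1 is in place before the arene exists. The two C6 atoms are the α-carbons of a 3-substituted glutaric acid whose C3 is the bridging methine, so the dimer can be built in two directions from one symmetrical core.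

## Logic of the disconnections

17 to 16: the two C8–C(=O) bonds are cut. C8 is the only hydrogen-bearing ring carbon of 16, so the position of acylation is not in question, and the enolisable ketones are kept out of the strongly basic ring-forming step. This removes eight carbons and two carbonyl groups. The forward step must acylate each ring once without cleaving the acid-sensitive bridge.

16 to 14: the C5–C6 bond of each benzene ring is cut, so both arenes disappear at once. What remains is a symmetrical chain compound with two 5-oxo ester arms, in which O1, the gem-dimethyl group and the cis relation of C5 and C8 are already fixed by the dihydropyran. The forward step needs the bridge-side carbanion (C6) to acylate at carbon. Oxygen acylation and aldol reaction between the 1,5-related ketones must be suppressed, and the closure must run twice on one molecule.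

14 to 4 and 12: both C7–C8 bonds (ketone carbon to CH2) are cut. C8 is the γ-methyl of 4, which becomes nucleophilic on deprotonation, and C7 is an acyl carbon at the carboxylic acid level. This gives a convergent union of two equivalents of one heterocycle with one symmetrical core. The forward step must be γ-selective and must stop after one addition per acyl group, which is why the acyl donor is the N-methoxy-N-methylamide 12.

12 to 10, 9, and then 6 and 7; 6 to 5: after the amide C–N bonds are changed back to the diacid, the two bonds from the bridging methine to the future C6 carbons are cut. The methine is then an aldehyde carbon and each arm a malonate. The forward sequence must condense an enolisable aldehyde cleanly, add a second malonate, and lose two carboxyl groups.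

4 to 3, and then 1 and 2: the O1–C2 ether bond is cut, then the C4–C4a bond (chroman numbering) formed by C-alkylation. The heterocycle reduces to two commodity chemicals. The forward steps need monoalkylation at carbon and Markovnikov closure through the enol oxygen to the conjugated enol ether ester.

## Other disconnections considered

Alternative 1: The cut is the C7–C8 bond of each benzene ring, with the pyran rings absent. In the forward step, Mg(OMe)2 in methanol would open both lactones of the bridged bis-pyranone A2, 3,3'-(6-methylheptane-1,1-diyl)bis[4-hydroxy-6-(3-methyl-2-oxobutyl)-2H-pyran-2-one]. In each resulting triketo ester the CH2 next to the isobutyryl group would attack the ester carbon (Claisen folding) to give A1.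
- In its favour: it follows the biosynthetic folding, and the acyl groups arrive with the chain. No Friedel–Crafts acylation is then needed on the acid-sensitive bridged polyphenol, which is better than the chosen plan. Base-mediated conversion of pyranones into acylphloroglucinols is also closer to established chemistry than the chosen key step, again better.
- Against it: A1 still lacks both pyran rings. C-prenylation at the one free ring carbon followed by cyclisation can close onto the hydroxyl next to the acyl group (target connectivity) or onto the hydroxyl next to the bridge (isomeric chroman). On two rings this leads to three constitutions, a question the chosen plan settles before the arene exists.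
- Further risks: the alkylidene-bridged bis(1,3-dicarbonyl) array of A2 and its ring-opened form can lose one half by retro-Michael reaction in base. The ester carbon sits next to the fully substituted bridge-bearing carbon, so aldol-type folding may compete with the Claisen mode.
- Step economy: up to A1 it is equal or slightly better; over the whole route it is about equal, with an isomer separation added.

Alternative 2: The cut is O1–C8a and C4–C4a of each pyran, so both heterocycles are fused late onto finished benzene rings. In the forward step, fluoride (CsF) would trigger 1,2-elimination on both rings of the bis(silylaryl triflate) A4, 1,1-bis[2,6-bis(benzyloxy)-4-(trifluoromethanesulfonyloxy)-3-(trimethylsilyl)phenyl]-6-methylheptane. The oxygen of 3-methylbut-2-enal would add to the aryne carbon remote from the flanking benzyloxy group (C8a); [2+2] closure, opening to the o-quinone methide and oxa-6π closure would give the bis(2H-chromene) A3. Hydrogenation would remove the four benzyl groups and saturate both C3=C4 bonds, arriving at 16.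
- In its favour: the arenes are bought and not built, one cheap enal supplies each pyran in one cascade, and no strong base is needed. The inductive effect of the C5 oxygen should steer the attack, so in principle the regiocontrol equals that of the chosen plan.
- Against it: A4 needs two hexasubstituted rings with adjacent silyl and triflate groups next to a crowded bridge, which costs many protecting-group and functionalisation steps. Step economy is clearly worse. Two arynes must be generated and trapped on one molecule, and ene reaction with the allylic C–H bonds of the enal or other insertions can compete.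
- The late acylation of 16 is the same as in the chosen plan (equal).
- Mechanistically both plans are one-ring-per-arm cascades; this one builds the heterocycle on the arene, the chosen one builds the arene on the heterocycle.

Alternative 3: The cut is the C8–C(=O) bond, as in the last step of the chosen route, but the bond is formed by a light-induced shift of an acyl group from oxygen. The tetraisobutyrate A6, made from 16, would be irradiated at 254 nm. Homolysis of an aryl ester O–C(=O) bond and in-cage recombination at C8 (ortho to the C7 ester, para to the C5 ester, the only free ring carbon) would give A5. Saponification of the two remaining esters would give 17.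
- In its favour: no Lewis or Brønsted acid touches the electron-rich bridged rings, which is better than step 9 of the chosen plan for the stability of the bridge. The regiochemistry is secured by substitution (equal), and A6 should store better than 16 (better).
- Against it: cage escape to phenols and decarbonylation of the isobutyryl radical are inherent losses of the photo-Fries reaction. The hydroxy ketone product absorbs at the irradiation wavelength and screens the substrate, and two migrations are needed on one molecule.
- It takes three operations in place of one, so step economy is worse.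
- It does not address ring construction: it needs 16 and therefore complements the chosen key step instead of replacing it.

Key step: step 8

Remarks on the chemistry:
- The target has no stereocentre.
- The precursor and product of the key step match the target atom for atom and are used with unchanged skeletons; no structural correction was needed.
- The base is changed. A hexamethyldisilazide is too weak to form the dianion of each arm stoichiometrically and would leave a mono-enolate that can lactonise through oxygen, so LiN(iPr)2 is used.
- The closure is classed as 6-(enolendo)-exo-trig.
- The precursor is kept as the dimethyl ester (smallest alkoxide leaving group that tolerates the γ-lithiation). It is released by a cold acidic quench and used without storage, because its 1,5-diketone can undergo intramolecular aldol condensation.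

## Route

Step 1
Reactants: 1 methyl acetoacetate (1.5 equiv); 2 prenyl bromide (1-bromo-3-methylbut-2-ene)
Product: 3 methyl 2-acetyl-5-methylhex-4-enoate
Conditions: K2CO3, acetone, reflux
Reagents that add atoms: none
Why: Acetoacetic ester alkylation: the stabilised enolate displaces the primary allylic bromide at carbon (SN2), and the excess of 1 should hold back dialkylation.

Step 2
Reactants: 3 methyl 2-acetyl-5-methylhex-4-enoate
Product: 4 methyl 2,2,6-trimethyl-3,4-dihydro-2H-pyran-5-carboxylate
Conditions: p-TsOH·H2O (10 mol%), toluene, 80 °C
Reagents that add atoms: none
Why: Acid-catalysed cycloisomerisation (intramolecular hydroalkoxylation): Markovnikov protonation of the trisubstituted alkene gives a tertiary cation that is captured by the enol oxygen of the β-keto ester in a six-membered closure. The conjugated β-alkoxy acrylate is the thermodynamic product.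

Step 3
Reactants: 5 6-methylheptan-1-ol
Product: 6 6-methylheptanal
Conditions: TEMPO (2,2,6,6-tetramethylpiperidin-1-oxyl, 10 mol%), PhI(OAc)2 (1.1 equiv), CH2Cl2, rt
Reagents that add atoms: none
Why: Oxoammonium-mediated oxidation of a primary alcohol, which stops at the aldehyde under anhydrous conditions.

Step 4
Reactants: 6 6-methylheptanal; 7 diethyl malonate (2.2 equiv)
Product: 9 tetraethyl 2-(5-methylhexyl)propane-1,1,3,3-tetracarboxylate, via diethyl 2-(6-methylheptylidene)malonate 8 (not isolated)
Conditions: piperidine (10 mol%), AcOH (10 mol%), toluene, reflux, Dean–Stark; then NaOEt (0.2 equiv), EtOH, rt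
Reagents that add atoms: none
Why: Knoevenagel condensation with azeotropic removal of water gives the alkylidene malonate, which takes up the second malonate by Michael addition under catalytic alkoxide; the aldehyde carbon becomes the future bridging methine.

Step 5
Reactants: 9 tetraethyl 2-(5-methylhexyl)propane-1,1,3,3-tetracarboxylate
Product: 10 3-(5-methylhexyl)pentanedioic acid
Conditions: 6 M HCl, AcOH, reflux
Reagents that add atoms: water, O
Why: Acidic hydrolysis of the four esters and thermal decarboxylation of both malonic acid units, the standard end of a malonic ester synthesis of 3-substituted glutaric acids.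

Step 6
Reactants: 10 3-(5-methylhexyl)pentanedioic acid
Product: 12 N1,N5-dimethoxy-N1,N5-dimethyl-3-(5-methylhexyl)pentanediamide, via 3-(5-methylhexyl)pentanedioyl dichloride 11 (not isolated)
Conditions: (COCl)2 (2.5 equiv), DMF (cat.), CH2Cl2, 0 °C to rt, volatiles removed; then MeNH(OMe)·HCl (2.4 equiv), pyridine, CH2Cl2, 0 °C to rt
Reagents that add atoms: N,O-dimethylhydroxylamine hydrochloride, CNOC.Cl; oxalyl chloride, O=C(Cl)C(Cl)=O (chlorine of 11 only)
Why: Acid chloride formation under Vilsmeier-type catalysis followed by amidation; an excess of oxalyl chloride should carry any cyclic anhydride on to the dichloride so that both ends become Weinreb amides.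

Step 7
Reactants: 4 methyl 2,2,6-trimethyl-3,4-dihydro-2H-pyran-5-carboxylate (2.6 equiv); 12 N1,N5-dimethoxy-N1,N5-dimethyl-3-(5-methylhexyl)pentanediamide
Product: 14 dimethyl 6,6'-[4-(5-methylhexyl)-2,6-dioxoheptane-1,7-diyl]bis(2,2-dimethyl-3,4-dihydro-2H-pyran-5-carboxylate), via γ-lithiated pyran ester 13 (not isolated)
Conditions: LiN(iPr)2 (2.5 equiv), THF, −78 °C; then 12, −78 to −40 °C; AcOH in THF at −78 °C, then aq. NH4Cl
Reagents that add atoms: none
Why: Kinetic γ-deprotonation of the cyclic β-alkoxy acrylate gives a dienolate whose α-carbon is fully substituted, so it should react at the exocyclic CH2, as dienolates of 3-alkoxycrotonates and of 6-methyl-1,3-dioxin-4-ones do. In the Weinreb ketone synthesis the chelated tetrahedral adduct holds each acyl group until the cold acidic quench, which prevents over-addition and keeps the acidic C8 methylene of the product masked. A slight deficit of base relative to 4 avoids attack of free amide base on 12.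

Step 8
Reactants: 14 dimethyl 6,6'-[4-(5-methylhexyl)-2,6-dioxoheptane-1,7-diyl]bis(2,2-dimethyl-3,4-dihydro-2H-pyran-5-carboxylate)
Product: 16 6,6'-(6-methylheptane-1,1-diyl)bis(2,2-dimethyl-3,4-dihydro-2H-chromene-5,7-diol), via mono-chroman keto ester 15 (not isolated)
Conditions: LiN(iPr)2 (6 equiv), THF, −78 °C, slow addition of 14 to the base; then DMPU, −78 °C to rt, argon; degassed 1 M HCl, 0 °C
Reagents that add atoms: none
Why: Proposed new method: each arm is a 5-oxo ester whose 3-oxo group is locked as the cis enol ether C4a=C8a, so LiN(iPr)2 should first remove the doubly activated C8–H (a ketone enolate conjugated with the β-alkoxy acrylate) and then the bridge-side C6–H, giving on each arm a dianion of the β-dicarbonyl type whose terminal carbon C6 is its most nucleophilic site. C6 adds to the ester carbon C5 in a 6-(enolendo)-exo-trig acyl substitution, methoxide leaves, and the resulting cyclohexadienone loses its C6 proton to give the 5,7-dioxido chroman, so each closure ends in an irreversible aromatisation. The closest known reaction types are the base-mediated Dieckmann-type cyclisation of 5-oxo esters to cyclohexane-1,3-diones, the Claisen cyclisation of 3,5-dioxoalkanoates to phloroglucinols, the intramolecular Claisen condensation of 2-(2-oxoalkyl)benzoates to naphthalene-1,3-diols and the carbon acylation of β-dicarbonyl dianions by esters; new here are the dihydropyran enol ether ester as the electrophilic half and the twofold execution on one glutarate core. Both rings close in the same mode, one after the other through 15, and no stereocentre is formed. The selectivity needed is chemoselectivity: adding 14 to excess base turns both ketones into enolates at once, which should shut down the aldol reaction between the 1,5-related carbonyl groups, and C8 cannot reach its own ester except through a four-membered ring. Carbon acylation is expected over oxygen acylation because esters acylate such dianions at the terminal carbon, whereas a mono-enolate would tend to lactonise to a 2-pyranone, which is why full dianion formation is specified. The pyran ring enforces the cis relation of the C8 methylene and the ester, charge delocalisation lowers the rotation barriers about C7–C8 and C8–C8a so that the U-shaped conformer can be reached, and DMPU is added to loosen lithium chelation between the enolate oxygen and O1 that would hold the unproductive rotamer.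

Step 9
Reactants: 16 6,6'-(6-methylheptane-1,1-diyl)bis(2,2-dimethyl-3,4-dihydro-2H-chromene-5,7-diol)
Product: 17 1,1'-[(6-methylheptane-1,1-diyl)bis(5,7-dihydroxy-2,2-dimethyl-3,4-dihydro-2H-chromene-6,8-diyl)]bis(2-methylpropan-1-one)
Conditions: i-PrCOCl (2.5 equiv), AlCl3 (5 equiv), CH2Cl2–MeNO2, 0 °C to rt; ice-cold 1 M HCl
Reagents that add atoms: isobutyryl chloride, CC(C)C(Cl)=O
Why: Friedel–Crafts acylation at C8, the only unsubstituted ring carbon, which is activated by the ortho C7 hydroxyl, ortho O1 and para C5 hydroxyl; any aryl ester formed first should rearrange under the same Lewis acid (Fries shift). The chelated ortho-hydroxy ketone deactivates each ring after one acylation, and the low temperature is chosen to spare the bis-benzylic bridge.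

## Compound list

1 | methyl acetoacetate | COC(=O)CC(C)=O | starting material
2 | prenyl bromide (1-bromo-3-methylbut-2-ene) | CC(C)=CCBr | starting material
3 | methyl 2-acetyl-5-methylhex-4-enoate | COC(=O)C(CC=C(C)C)C(C)=O | intermediate
4 | methyl 2,2,6-trimethyl-3,4-dihydro-2H-pyran-5-carboxylate | COC(=O)C1=C(C)OC(C)(C)CC1 | intermediate
5 | 6-methylheptan-1-ol | CC(C)CCCCCO | starting material
6 | 6-methylheptanal | CC(C)CCCCC=O | intermediate
7 | diethyl malonate | CCOC(=O)CC(=O)OCC | starting material
8 | diethyl 2-(6-methylheptylidene)malonate | CCOC(=O)C(=CCCCCC(C)C)C(=O)OCC | intermediate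
9 | tetraethyl 2-(5-methylhexyl)propane-1,1,3,3-tetracarboxylate | CCOC(=O)C(C(=O)OCC)C(CCCCC(C)C)C(C(=O)OCC)C(=O)OCC | intermediate
10 | 3-(5-methylhexyl)pentanedioic acid | CC(C)CCCCC(CC(=O)O)CC(=O)O | intermediate
11 | 3-(5-methylhexyl)pentanedioyl dichloride | CC(C)CCCCC(CC(=O)Cl)CC(=O)Cl | intermediate
12 | N1,N5-dimethoxy-N1,N5-dimethyl-3-(5-methylhexyl)pentanediamide | CC(C)CCCCC(CC(=O)N(C)OC)CC(=O)N(C)OC | intermediate
13 | lithium (2,2-dimethyl-6-methylideneoxan-5-ylidene)(methoxy)methanolate (γ-lithiated pyran ester) | [Li+].[O-]C(OC)=C1CCC(C)(C)OC1=C | intermediate
14 | dimethyl 6,6'-[4-(5-methylhexyl)-2,6-dioxoheptane-1,7-diyl]bis(2,2-dimethyl-3,4-dihydro-2H-pyran-5-carboxylate) | CC(C)CCCCC(CC(=O)CC1=C(C(=O)OC)CCC(C)(C)O1)CC(=O)CC1=C(C(=O)OC)CCC(C)(C)O1 | intermediate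
15 | methyl 6-[4-(5,7-dihydroxy-2,2-dimethyl-3,4-dihydro-2H-chromen-6-yl)-9-methyl-2-oxodecyl]-2,2-dimethyl-3,4-dihydro-2H-pyran-5-carboxylate | CC(C)CCCCC(CC(=O)CC1=C(C(=O)OC)CCC(C)(C)O1)c1c(O)c2CCC(C)(C)Oc2cc1O | intermediate
16 | 6,6'-(6-methylheptane-1,1-diyl)bis(2,2-dimethyl-3,4-dihydro-2H-chromene-5,7-diol) | CC(C)CCCCC(c1c(O)c2CCC(C)(C)Oc2cc1O)c1c(O)c2CCC(C)(C)Oc2cc1O | intermediate
17 | 1,1'-[(6-methylheptane-1,1-diyl)bis(5,7-dihydroxy-2,2-dimethyl-3,4-dihydro-2H-chromene-6,8-diyl)]bis(2-methylpropan-1-one) | CC(C)CCCCC(c1c(O)c2c(c(C(=O)C(C)C)c1O)OC(C)(C)CC2)c1c(O)c2c(c(C(=O)C(C)C)c1O)OC(C)(C)CC2 | target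

## Step count and least certain steps

Total step count: 9. Longest linear sequence: 7 steps (5 to 6 to 9 to 10 to 12 to 14 to 16 to 17); the branch from 1 and 2 to 4 adds 2 steps.

**Step 8 (key step, proposed new method).**
- What may go wrong: deprotonation at the bridge side may be incomplete, or carbon attack on an ester that is deactivated both as a vinylogous carbonate and by charge delocalisation may be slow. Lactonisation through the enolate oxygen, or aldol condensation between the two arms during warming, could then take over. The sequence may also stall after the first ring closure, and the polyphenoxide may oxidise in air during the quench.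
- Fallback with known chemistry: it sets out from 2 and 6 and rejoins the route at 17, bypassing steps 8 and 9. 2-Methyl-1-(2,4,6-trihydroxyphenyl)propan-1-one F1 would be C-prenylated with 2 (aqueous KOH, 0 °C) to 2-methyl-1-[2,4,6-trihydroxy-3-(3-methylbut-2-enyl)phenyl]propan-1-one F2. Acid-mediated cyclisation (p-TsOH, toluene) would give 1-(5,7-dihydroxy-2,2-dimethyl-3,4-dihydro-2H-chromen-8-yl)-2-methylpropan-1-one F3. Two equivalents of F3 would then be condensed with 6 under mild acid catalysis (hydroxyalkylation, then Friedel–Crafts alkylation through the o-quinone methide) at C6, the only free ring carbon, to give 17.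
- Cost of the fallback: ring closure of F2 onto the other hydroxyl competes, so a chromatographic separation is needed and the regiocontrol of the main plan is lost.

**Step 7.**
- What may go wrong: proton transfer from the α-methylene of the amide, or from the first adduct, may quench the dienolate. A tetrahedral adduct may collapse early and then enolise or lactonise onto the cis ester, or acylation may stop after one arm. The product may also undergo intramolecular aldol condensation of its 1,5-diketone during work-up.
- Fallback: it sets out from 4 and 11 and rejoins at 14. The dienolate 13 would be trapped with Me3SiCl to give the silyl ketene acetal [(2,2-dimethyl-6-methylideneoxan-5-ylidene)(methoxy)methoxy]trimethylsilane F4. F4 would then be acylated at its γ-carbon by both acid chloride groups of 11 (CH2Cl2, −78 °C, catalytic Me3SiOTf if needed) in a vinylogous Mukaiyama-type acylation that needs no base.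

**Step 9.**
- What may go wrong: the bis-benzylic bridge may be cleaved or migrate by ipso-protonation (retro-Friedel–Crafts) under the Lewis acid, the second ring may be acylated incompletely, or the acyl group may remain on oxygen.
- Fallback: it sets out from 16 and rejoins at 17. Protection of all four phenols (MeOCH2Cl, NaH, DMF) would give 6,6'-(6-methylheptane-1,1-diyl)bis[5,7-bis(methoxymethoxy)-2,2-dimethyl-3,4-dihydro-2H-chromene] F5. Directed ortho-metalation (n-BuLi, TMEDA, THF, 0 °C) would give the 8,8'-dilithio derivative F6, not isolated. Quenching with N-methoxy-N-methylisobutyramide would give the 8,8'-bis(isobutyryl) tetrakis(methoxymethyl) ether F7. Dilute HCl in MeOH would then release 17, at a stage where each ring is already deactivated by its ketone.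

**Step 4.**
- What may go wrong: the enolisable aldehyde may self-condense, the alkylidene malonate may deconjugate to the β,γ-isomer and block the Michael addition, or the adduct may revert by retro-Michael reaction.
- Fallback: it sets out from 6 and rejoins at 10. Horner–Wadsworth–Emmons olefination with triethyl phosphonoacetate (NaH, THF) would give ethyl (E)-8-methylnon-2-enoate F8. Michael addition of 7 (NaOEt, EtOH) would give triethyl 2-(5-methylhexyl)propane-1,1,3-tricarboxylate F9. Hydrolysis and decarboxylation as in step 5 would give 10.

## Further compounds

F1 | step 8 | 2-methyl-1-(2,4,6-trihydroxyphenyl)propan-1-one | CC(C)C(=O)c1c(O)cc(O)cc1O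
F2 | step 8 | 2-methyl-1-[2,4,6-trihydroxy-3-(3-methylbut-2-enyl)phenyl]propan-1-one | CC(C)C(=O)c1c(O)cc(O)c(CC=C(C)C)c1O
F3 | step 8 | 1-(5,7-dihydroxy-2,2-dimethyl-3,4-dihydro-2H-chromen-8-yl)-2-methylpropan-1-one | CC(C)C(=O)c1c(O)cc(O)c2CCC(C)(C)Oc12
F4 | step 7 | [(2,2-dimethyl-6-methylideneoxan-5-ylidene)(methoxy)methoxy]trimethylsilane | COC(O[Si](C)(C)C)=C1CCC(C)(C)OC1=C
F5 | step 9 | 6,6'-(6-methylheptane-1,1-diyl)bis[5,7-bis(methoxymethoxy)-2,2-dimethyl-3,4-dihydro-2H-chromene] | CC(C)CCCCC(c1c(OCOC)c2CCC(C)(C)Oc2cc1OCOC)c1c(OCOC)c2CCC(C)(C)Oc2cc1OCOC
F6 | step 9 | 8,8'-dilithio derivative of F5 | CC(C)CCCCC(c1c(OCOC)c2CCC(C)(C)Oc2c([Li])c1OCOC)c1c(OCOC)c2CCC(C)(C)Oc2c([Li])c1OCOC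
F7 | step 9 | 1,1'-[(6-methylheptane-1,1-diyl)bis(5,7-bis(methoxymethoxy)-2,2-dimethyl-3,4-dihydro-2H-chromene-6,8-diyl)]bis(2-methylpropan-1-one) | CC(C)CCCCC(c1c(OCOC)c2c(c(C(=O)C(C)C)c1OCOC)OC(C)(C)CC2)c1c(OCOC)c2c(c(C(=O)C(C)C)c1OCOC)OC(C)(C)CC2
F8 | step 4 | ethyl (E)-8-methylnon-2-enoate | CCOC(=O)/C=C/CCCCC(C)C
F9 | step 4 | triethyl 2-(5-methylhexyl)propane-1,1,3-tricarboxylate | CCOC(=O)CC(CCCCC(C)C)C(C(=O)OCC)C(=O)OCC
A1 | alternative 1 | 1,1'-[(6-methylheptane-1,1-diyl)bis(2,4,6-trihydroxybenzene-3,1-diyl)]bis(2-methylpropan-1-one) | CC(C)CCCCC(c1c(O)cc(O)c(C(=O)C(C)C)c1O)c1c(O)cc(O)c(C(=O)C(C)C)c1O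
A2 | alternative 1 | 3,3'-(6-methylheptane-1,1-diyl)bis[4-hydroxy-6-(3-methyl-2-oxobutyl)-2H-pyran-2-one] | CC(C)CCCCC(C1=C(O)C=C(CC(=O)C(C)C)OC1=O)C1=C(O)C=C(CC(=O)C(C)C)OC1=O
A3 | alternative 2 | 1,1-bis(5,7-dibenzyloxy-2,2-dimethyl-2H-chromen-6-yl)-6-methylheptane | CC(C)CCCCC(c1c(OCc2ccccc2)cc3OC(C)(C)C=Cc3c1OCc1ccccc1)c1c(OCc2ccccc2)cc3OC(C)(C)C=Cc3c1OCc1ccccc1
A4 | alternative 2 | 1,1-bis[2,6-bis(benzyloxy)-4-(trifluoromethanesulfonyloxy)-3-(trimethylsilyl)phenyl]-6-methylheptane | CC(C)CCCCC(c1c(OCc2ccccc2)c([Si](C)(C)C)c(OS(=O)(=O)C(F)(F)F)cc1OCc1ccccc1)c1c(OCc2ccccc2)c([Si](C)(C)C)c(OS(=O)(=O)C(F)(F)F)cc1OCc1ccccc1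
A5 | alternative 3 | 5,5'-di-O-isobutyrate of 17 | CC(C)CCCCC(c1c(OC(=O)C(C)C)c2CCC(C)(C)Oc2c(C(=O)C(C)C)c1O)c1c(OC(=O)C(C)C)c2CCC(C)(C)Oc2c(C(=O)C(C)C)c1O
A6 | alternative 3 | 5,5',7,7'-tetra-O-isobutyrate of 16 | CC(C)CCCCC(c1c(OC(=O)C(C)C)c2CCC(C)(C)Oc2cc1OC(=O)C(C)C)c1c(OC(=O)C(C)C)c2CCC(C)(C)Oc2cc1OC(=O)C(C)C
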